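**Plan**

- Numbering (serrulatane): C1 = ArCH(CH3), C2, C3, C4 = ArCH bearing the chain; aromatic C5–C10 (C9 carries C1, C10 carries C4); chain C11–C16.
- Retrosynthesis: remove the two O-benzyl groups; cut C3–C4 (ring B) to an open primary bromide/E-styrene; then cut C10–C4 (aryl–alkenyl), C9–C1 (Claisen) and C13–C14 (chain).
- Forward: aromatic ring A is bought as methyl 2,3-dihydroxybenzoate; the C1–C3 arm is added by O-allylation/aromatic Claisen, the C4/C11–C16 arm by carboalumination/cross-coupling; ring B is closed last by a CuH-catalysed intramolecular hydroalkylation that forms C3–C4.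
- Stereochemistry: C15 is bought; C1 is set by Pd catalysis at a C–O bond and relayed to carbon by [3,3] chirality transfer; C4 and C11 arise together in the ring closure by ligand-controlled syn addition of Cu–H to the E alkene.
- Enabling feature: C4 is benzylic to C10, so C4=C11 is a styrene that takes copper at C4; C3 hangs on the ortho carbon C9 through C1–C2, so C4–Cu and C3–Br are placed for a six-membered closure of ring B onto ring A.

Key step: step 14

Assumption: the sense of induction of the Trost ligand (step 3) and of DTBM-SEGPHOS (step 14) is assigned by analogy with the closest substrate classes; if the opposite face is delivered, the ligand antipode is used and nothing else changes.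

Step 1
Reactants: 1 methyl 2,3-dihydroxybenzoate
Product: 2 methyl 5-bromo-2,3-dihydroxybenzoate
Conditions: Br2 (1.0 equiv), AcOH, rt
Reagents that add atoms: bromine, BrBr
Why: Electrophilic aromatic bromination should go para to the chelated C2 hydroxyl and meta to the ester (the future C10), since the other open positions are para or ortho to the ester.

Step 2
Reactants: 3 (E)-pent-3-en-2-ol (racemic)
Product: 4 methyl (E)-pent-3-en-2-yl carbonate (racemic)
Conditions: ClCO2Me, pyridine, CH2Cl2, 0 °C
Reagents that add atoms: methyl chloroformate, COC(=O)Cl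
Why: Carbonate formation by O-acylation; the racemate is sufficient because the allylpalladium cation derived from it in step 3 is symmetrical.

Step 3
Reactants: 2 methyl 5-bromo-2,3-dihydroxybenzoate; 4 methyl (E)-pent-3-en-2-yl carbonate
Product: 5 methyl 5-bromo-2-hydroxy-3-{[(2S,3E)-pent-3-en-2-yl]oxy}benzoate
Conditions: Pd2(dba)3·CHCl3 (1 mol %), (S,S)-DACH-phenyl Trost ligand (3 mol %), CH2Cl2, rt
Reagents that add atoms: none
Why: Trost asymmetric allylic alkylation of a phenol: ionisation gives the symmetrical syn,syn-1,3-dimethylallylpalladium cation, the ligand directs the phenoxide to one enantiotopic terminus to give the S ether with the E alkene, and the C3 hydroxyl reacts because the C2 hydroxyl is tied up in the hydrogen bond to the ester.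

Step 4
Reactants: 5 methyl 5-bromo-2-hydroxy-3-{[(2S,3E)-pent-3-en-2-yl]oxy}benzoate
Product: 6 methyl 5-bromo-2-methoxy-3-{[(2S,3E)-pent-3-en-2-yl]oxy}benzoate
Conditions: MeI, K2CO3, DMF, 40 °C
Reagents that add atoms: iodomethane, CI
Why: Williamson methylation of the remaining salicylate-type phenol installs the C7 methoxy group before the C8 oxygen is freed again.

Step 5
Reactants: 6 methyl 5-bromo-2-methoxy-3-{[(2S,3E)-pent-3-en-2-yl]oxy}benzoate
Product: 8 methyl 5-bromo-3-hydroxy-2-methoxy-4-[(2R,3E)-pent-3-en-2-yl]benzoate, via ortho-dienone 7 (not isolated)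
Conditions: Eu(fod)3 (10 mol %), PhMe, 100 °C
Reagents that add atoms: none
Why: Aromatic Claisen rearrangement to the only free ortho carbon (C9) through a chair transition state with both methyl groups equatorial, which should transfer the S C–O centre into the R benzylic centre C1 and keep the alkene E; dienone 7 then tautomerises to the phenol.

Step 6
Reactants: 8 methyl 5-bromo-3-hydroxy-2-methoxy-4-[(2R,3E)-pent-3-en-2-yl]benzoate
Product: 9 methyl 3-(benzyloxy)-5-bromo-2-methoxy-4-[(2R,3E)-pent-3-en-2-yl]benzoate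
Conditions: BnBr, K2CO3, DMF, 50 °C
Reagents that add atoms: benzyl bromide, BrCc1ccccc1
Why: Williamson benzylation protects the C8 phenol, which would otherwise quench the copper intermediates of step 14 or close a chroman onto the C3 bromide.

Step 7
Reactants: 9 methyl 3-(benzyloxy)-5-bromo-2-methoxy-4-[(2R,3E)-pent-3-en-2-yl]benzoate
Product: 10 methyl 3-(benzyloxy)-5-bromo-4-[(2R)-but-3-en-2-yl]-2-methoxybenzoate
Conditions: ethylene (5 bar), second-generation Hoveyda–Grubbs catalyst RuCl2(SIMes)(=CH-C6H4-2-OiPr) (5 mol %), 1,4-benzoquinone (10 mol %), CH2Cl2, 40 °C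
Reagents that add atoms: ethylene, C=C
Why: Ethenolysis (cross-metathesis with ethylene) trims the propenyl group to the vinyl group without touching C1, and benzoquinone suppresses ruthenium hydride isomerisation of the allylic, benzylic product.

Step 8
Reactants: 11 (R)-3-bromo-2-methylpropan-1-ol
Product: 12 (R)-[(3-bromo-2-methylpropoxy)methyl]benzene
Conditions: benzyl 2,2,2-trichloroacetimidate, TfOH (cat.), cyclohexane/CH2Cl2, rt
Reagents that add atoms: benzyl 2,2,2-trichloroacetimidate, ClC(Cl)(Cl)C(=N)OCc1ccccc1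
Why: Acid-catalysed imidate benzylation avoids the alkoxide that would close an oxetane or eliminate HBr; the stereocentre (future C15) is not involved.

Step 9
Reactants: 12 (R)-[(3-bromo-2-methylpropoxy)methyl]benzene; 13 4-bromo-1-(trimethylsilyl)but-1-yne
Product: 15 (S)-[7-(benzyloxy)-6-methylhept-1-yn-1-yl]trimethylsilane, via Grignard reagent 14 (not isolated)
Conditions: 13, Mg, THF; then 12, Li2CuCl4 (3 mol %), NMP/THF, 0 °C to rt
Reagents that add atoms: none
Why: Kochi-type copper-catalysed sp3–sp3 coupling of a primary Grignard reagent with a primary bromide forms C13–C14; the silyl group masks the alkyne C–H and the stereocentre is one carbon away from the reacting centre.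

Step 10
Reactants: 15 (S)-[7-(benzyloxy)-6-methylhept-1-yn-1-yl]trimethylsilane
Product: 16 (S)-{[(2-methylhept-6-yn-1-yl)oxy]methyl}benzene
Conditions: K2CO3 (0.2 equiv), MeOH, rt
Reagents that add atoms: none
Why: Methoxide-mediated protodesilylation of the alkynylsilane frees the terminal alkyne.

Step 11
Reactants: 16 (S)-{[(2-methylhept-6-yn-1-yl)oxy]methyl}benzene; 10 methyl 3-(benzyloxy)-5-bromo-4-[(2R)-but-3-en-2-yl]-2-methoxybenzoate
Product: 18 methyl 3-(benzyloxy)-5-[(1E,6S)-7-(benzyloxy)-2,6-dimethylhept-1-en-1-yl]-4-[(2R)-but-3-en-2-yl]-2-methoxybenzoate, via alkenyldimethylalane 17 (not isolated)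
Conditions: Me3Al (2 equiv), Cp2ZrCl2 (0.25 equiv), CH2Cl2, 0 °C to rt; volatiles removed; then 10, ZnCl2 (0.2 equiv), Pd(P(t-Bu)3)2 (5 mol %), THF, 50 °C
Reagents that add atoms: trimethylaluminium, C[Al](C)C
Why: Negishi zirconium-catalysed syn-methylalumination puts methyl on the internal and aluminium on the terminal alkyne carbon, and the palladium/zinc-catalysed cross-coupling with the aryl bromide proceeds with retention, so the E-trisubstituted C4=C11 styrene should result.

Step 12
Reactants: 18 methyl 3-(benzyloxy)-5-[(1E,6S)-7-(benzyloxy)-2,6-dimethylhept-1-en-1-yl]-4-[(2R)-but-3-en-2-yl]-2-methoxybenzoate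
Product: 20 methyl 3-(benzyloxy)-5-[(1E,6S)-7-(benzyloxy)-2,6-dimethylhept-1-en-1-yl]-4-[(2R)-4-hydroxybutan-2-yl]-2-methoxybenzoate, via B-alkyl-9-BBN adduct 19 (not isolated)
Conditions: 9-BBN (1.5 equiv), THF, 0 °C to rt; then H2O2, aq NaOAc, 0 °C
Reagents that add atoms: hydrogen peroxide, OO
Why: Brown hydroboration with 9-BBN is anti-Markovnikov and selective for the monosubstituted alkene over the trisubstituted styrene, and the buffered oxidation spares the methyl ester.

Step 13
Reactants: 20 methyl 3-(benzyloxy)-5-[(1E,6S)-7-(benzyloxy)-2,6-dimethylhept-1-en-1-yl]-4-[(2R)-4-hydroxybutan-2-yl]-2-methoxybenzoate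
Product: 21 methyl 3-(benzyloxy)-5-[(1E,6S)-7-(benzyloxy)-2,6-dimethylhept-1-en-1-yl]-4-[(2R)-4-bromobutan-2-yl]-2-methoxybenzoate
Conditions: CBr4, PPh3, CH2Cl2, 0 °C
Reagents that add atoms: tetrabromomethane, BrC(Br)(Br)Br
Why: Appel reaction converts the primary alcohol at C3 into the bromide under neutral conditions that leave the ester, the benzyl ethers and the alkene untouched.

Step 14
Reactants: 21 methyl 3-(benzyloxy)-5-[(1E,6S)-7-(benzyloxy)-2,6-dimethylhept-1-en-1-yl]-4-[(2R)-4-bromobutan-2-yl]-2-methoxybenzoate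
Product: 23 methyl (5R,8S)-4-(benzyloxy)-8-[(2S,6S)-7-(benzyloxy)-6-methylheptan-2-yl]-3-methoxy-5-methyl-5,6,7,8-tetrahydronaphthalene-2-carboxylate, via benzylcopper species 22 (not isolated)
Conditions: Cu(OAc)2 (10 mol %), (R)-DTBM-SEGPHOS (11 mol %), (MeO)2MeSiH (3 equiv), LiOMe (2 equiv), THF, 40 °C
Reagents that add atoms: none
Why: Proposed new method: the ligated copper hydride (from Cu(OAc)2, the bisphosphine and the silane) is expected to add syn across the E C4=C11 styrene with copper at benzylic C4 and hydride at C11, and benzylcopper 22 then displaces the primary bromide at C3 (oxidative addition to trivalent copper and C–C reductive elimination, retention at C4), while LiOMe and the silane return Cu–Br to Cu–H. The closest known reaction type is the CuH-catalysed enantioselective intramolecular hydroalkylation of halide-tethered E β-monosubstituted styrenes, which gives cyclobutanes, cyclopentanes, indanes and six-membered heterocycles; the extension here is to a β,β-disubstituted styrene and a six-membered carbocycle. Ring B closes in the 6-exo-tet mode. C4 is set by the alkene face that the ligand selects for hydrocupration (catalyst control, placing the side chain trans to the C1 methyl group), and C11 is tied to C4 by the syn addition, which maps the E alkene onto the 4S,11S pair. The step needs copper at C4 and not at C11, which the C10 aryl group and the fully substituted C11 secure. It also needs C-alkylation to outrun protonation of 22 and reduction of the C–Br bond, which the six-membered transition state, the aprotic medium and the benzylated phenol favour.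

Step 15
Reactants: 23 methyl (5R,8S)-4-(benzyloxy)-8-[(2S,6S)-7-(benzyloxy)-6-methylheptan-2-yl]-3-methoxy-5-methyl-5,6,7,8-tetrahydronaphthalene-2-carboxylate
Product: 24 methyl (5R,8S)-4-hydroxy-8-[(2S,6S)-7-hydroxy-6-methylheptan-2-yl]-3-methoxy-5-methyl-5,6,7,8-tetrahydronaphthalene-2-carboxylate
Conditions: H2 (1 atm), Pd/C (10 %), EtOAc/MeOH, rt
Reagents that add atoms: none
Why: Hydrogenolysis of the aryl and alkyl benzyl ethers in one operation; no other reducible group remains and no stereocentre is touched.

**Compound list**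

1 | methyl 2,3-dihydroxybenzoate | COC(=O)c1cccc(O)c1O | starting material
2 | methyl 5-bromo-2,3-dihydroxybenzoate | COC(=O)c1cc(Br)cc(O)c1O | intermediate
3 | (E)-pent-3-en-2-ol (racemic) | C/C=C/C(C)O | starting material
4 | methyl (E)-pent-3-en-2-yl carbonate (racemic) | COC(=O)OC(C)/C=C/C | intermediate
5 | methyl 5-bromo-2-hydroxy-3-{[(2S,3E)-pent-3-en-2-yl]oxy}benzoate | COC(=O)c1cc(Br)cc(O[C@@H](C)/C=C/C)c1O | intermediate
6 | methyl 5-bromo-2-methoxy-3-{[(2S,3E)-pent-3-en-2-yl]oxy}benzoate | COC(=O)c1cc(Br)cc(O[C@@H](C)/C=C/C)c1OC | intermediate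
7 | methyl (4S)-5-bromo-2-methoxy-3-oxo-4-[(2R,3E)-pent-3-en-2-yl]cyclohexa-1,5-diene-1-carboxylate (ortho-dienone) | COC(=O)C1=C(OC)C(=O)[C@H]([C@H](C)/C=C/C)C(Br)=C1 | intermediate
8 | methyl 5-bromo-3-hydroxy-2-methoxy-4-[(2R,3E)-pent-3-en-2-yl]benzoate | COC(=O)c1cc(Br)c([C@H](C)/C=C/C)c(O)c1OC | intermediate
9 | methyl 3-(benzyloxy)-5-bromo-2-methoxy-4-[(2R,3E)-pent-3-en-2-yl]benzoate | COC(=O)c1cc(Br)c([C@H](C)/C=C/C)c(OCc2ccccc2)c1OC | intermediate
10 | methyl 3-(benzyloxy)-5-bromo-4-[(2R)-but-3-en-2-yl]-2-methoxybenzoate | COC(=O)c1cc(Br)c([C@H](C)C=C)c(OCc2ccccc2)c1OC | intermediate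
11 | (R)-3-bromo-2-methylpropan-1-ol | BrC[C@H](C)CO | starting material
12 | (R)-[(3-bromo-2-methylpropoxy)methyl]benzene | BrC[C@H](C)COCc1ccccc1 | intermediate
13 | 4-bromo-1-(trimethylsilyl)but-1-yne | C[Si](C)(C)C#CCCBr | starting material
14 | [4-(trimethylsilyl)but-3-yn-1-yl]magnesium bromide (Grignard reagent) | C[Si](C)(C)C#CCC[Mg]Br | intermediate
15 | (S)-[7-(benzyloxy)-6-methylhept-1-yn-1-yl]trimethylsilane | C[Si](C)(C)C#CCCC[C@H](C)COCc1ccccc1 | intermediate
16 | (S)-{[(2-methylhept-6-yn-1-yl)oxy]methyl}benzene | C#CCCC[C@H](C)COCc1ccccc1 | intermediate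
17 | [(1E,6S)-7-(benzyloxy)-2,6-dimethylhept-1-en-1-yl]dimethylalane | C[Al](C)/C=C(\C)CCC[C@H](C)COCc1ccccc1 | intermediate
18 | methyl 3-(benzyloxy)-5-[(1E,6S)-7-(benzyloxy)-2,6-dimethylhept-1-en-1-yl]-4-[(2R)-but-3-en-2-yl]-2-methoxybenzoate | COC(=O)c1cc(/C=C(\C)CCC[C@H](C)COCc2ccccc2)c([C@H](C)C=C)c(OCc2ccccc2)c1OC | intermediate
19 | B-alkyl-9-BBN adduct of 18 (boron on the terminal carbon C3) | COC(=O)c1cc(/C=C(\C)CCC[C@H](C)COCc2ccccc2)c([C@H](C)CCB2C3CCCC2CCC3)c(OCc2ccccc2)c1OC | intermediate
20 | methyl 3-(benzyloxy)-5-[(1E,6S)-7-(benzyloxy)-2,6-dimethylhept-1-en-1-yl]-4-[(2R)-4-hydroxybutan-2-yl]-2-methoxybenzoate | COC(=O)c1cc(/C=C(\C)CCC[C@H](C)COCc2ccccc2)c([C@H](C)CCO)c(OCc2ccccc2)c1OC | intermediate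
21 | methyl 3-(benzyloxy)-5-[(1E,6S)-7-(benzyloxy)-2,6-dimethylhept-1-en-1-yl]-4-[(2R)-4-bromobutan-2-yl]-2-methoxybenzoate | COC(=O)c1cc(/C=C(\C)CCC[C@H](C)COCc2ccccc2)c([C@H](C)CCBr)c(OCc2ccccc2)c1OC | intermediate
22 | benzylcopper species from syn Cu–H addition to 21 (copper on C4, 4S,11S; bisphosphine ligand omitted) | COC(=O)c1cc([C@@H]([Cu])[C@@H](C)CCC[C@H](C)COCc2ccccc2)c([C@H](C)CCBr)c(OCc2ccccc2)c1OC | intermediate
23 | methyl (5R,8S)-4-(benzyloxy)-8-[(2S,6S)-7-(benzyloxy)-6-methylheptan-2-yl]-3-methoxy-5-methyl-5,6,7,8-tetrahydronaphthalene-2-carboxylate | COC(=O)c1cc2c(c(OCc3ccccc3)c1OC)[C@H](C)CC[C@H]2[C@@H](C)CCC[C@H](C)COCc1ccccc1 | intermediate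
24 | methyl (5R,8S)-4-hydroxy-8-[(2S,6S)-7-hydroxy-6-methylheptan-2-yl]-3-methoxy-5-methyl-5,6,7,8-tetrahydronaphthalene-2-carboxylate | COC(=O)c1cc2c(c(O)c1OC)[C@H](C)CC[C@H]2[C@@H](C)CCC[C@H](C)CO | target

**Step count**

Total steps: 15. Longest linear sequence: 11 steps (1 → 2 → 5 → 6 → 8 → 9 → 10 → 18 → 20 → 21 → 23 → 24; the branch from 3 through step 2 is equally long).

**Steps most likely to fail, with fallbacks**

1. Step 14 (Proposed new method). Hydrocupration of the trisubstituted, ortho-substituted styrene may be slower than reduction of the C–Br bond or protonation of the organocopper, or the ligand may fail to override the facial bias of the substrate. The fallback uses known chemistry, sets out from 21 and returns at 23. Brown asymmetric hydroboration of 21 with the enantiomer of monoisopinocampheylborane that delivers hydrogen to the C11 face leading to 11S, then buffered oxidation, should give the benzylic alcohol F1 (syn addition, boron and then oxygen on benzylic C4, C11 set by the reagent). Dess–Martin oxidation should give the aryl ketone F2 with C11 retained. PPh3 in MeCN at reflux should convert the primary bromide into the phosphonium bromide F3. NaHMDS in THF at −78 °C to rt should then close the same C3–C4 bond as an alkene by intramolecular Wittig olefination, giving the dihydronaphthalene F4. Iridium-catalysed asymmetric hydrogenation of this trisubstituted cyclic styrene with a chiral P,N-ligand complex of the [Ir(cod)(PHOX)]BArF class (H2, 50 bar, CH2Cl2) should set C4 under catalyst control and give 23 without touching the benzyl ethers.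

2. Step 3. The phenoxide may discriminate poorly between the enantiotopic termini of the allylpalladium cation, the electron-poor aryl ether may re-ionise and erode the enantiomeric purity, or allylation may occur at the chelated C2 hydroxyl. The fallback sets out from 2 and returns at 5. Corey–Bakshi–Shibata reduction of commercial (E)-pent-3-en-2-one with the (S)-Me-CBS oxazaborolidine and BH3·SMe2 should give (2R,3E)-pent-3-en-2-ol F5. Mitsunobu etherification of 2 with F5 (PPh3, DIAD, THF, 0 °C) should then give 5 with inversion at the carbinol carbon. The stereocentre is thus made by a reagent-controlled reduction and transferred by SN2 displacement instead of by asymmetric allylic alkylation.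

3. Step 7. Ethenolysis of the hindered internal alkene may stall, or ruthenium hydride species may move the double bond into conjugation with the arene and destroy C1. The fallback sets out from 9 and returns at 10. Lemieux–Johnson cleavage of 9 (OsO4 cat., NaIO4, 2,6-lutidine, dioxane/water) should give the α-aryl aldehyde F6. Wittig methylenation with Ph3P=CH2 in THF at −78 °C, where the twisted, hindered α-aryl centre should resist enolisation, should then give 10.

**Further compounds**

F1 | step 14 | methyl 3-(benzyloxy)-5-[(1S,2S,6S)-7-(benzyloxy)-1-hydroxy-2,6-dimethylheptyl]-4-[(2R)-4-bromobutan-2-yl]-2-methoxybenzoate | COC(=O)c1cc([C@@H](O)[C@@H](C)CCC[C@H](C)COCc2ccccc2)c([C@H](C)CCBr)c(OCc2ccccc2)c1OC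
F2 | step 14 | methyl 3-(benzyloxy)-5-[(2S,6S)-7-(benzyloxy)-2,6-dimethylheptanoyl]-4-[(2R)-4-bromobutan-2-yl]-2-methoxybenzoate | COC(=O)c1cc(C(=O)[C@@H](C)CCC[C@H](C)COCc2ccccc2)c([C@H](C)CCBr)c(OCc2ccccc2)c1OC
F3 | step 14 | {(3R)-3-[2-(benzyloxy)-6-[(2S,6S)-7-(benzyloxy)-2,6-dimethylheptanoyl]-3-methoxy-4-(methoxycarbonyl)phenyl]butyl}triphenylphosphonium bromide | COC(=O)c1cc(C(=O)[C@@H](C)CCC[C@H](C)COCc2ccccc2)c([C@H](C)CC[P+](c2ccccc2)(c2ccccc2)c2ccccc2)c(OCc2ccccc2)c1OC.[Br-]
F4 | step 14 | methyl (5R)-4-(benzyloxy)-8-[(2S,6S)-7-(benzyloxy)-6-methylheptan-2-yl]-3-methoxy-5-methyl-5,6-dihydronaphthalene-2-carboxylate | COC(=O)c1cc2c(c(OCc3ccccc3)c1OC)[C@H](C)CC=C2[C@@H](C)CCC[C@H](C)COCc1ccccc1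
F5 | step 3 | (2R,3E)-pent-3-en-2-ol | O[C@H](C)/C=C/C
F6 | step 7 | methyl 3-(benzyloxy)-5-bromo-2-methoxy-4-[(2S)-1-oxopropan-2-yl]benzoate | COC(=O)c1cc(Br)c([C@H](C)C=O)c(OCc2ccccc2)c1OC
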